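**Retrosynthetic overview**

- The strategy rests on the only stereocentre, C3 of the chroman-4-one ring: a tertiary carbon alpha to the C4 ketone that carries the 7-methoxy-2,2-dimethylchromen-6-yl group. The bond from C3 to chromene C6 is the disconnection.
- That bond is cut to racemic 3-bromochromanone 10 and arylzinc iodide 12. They are joined by an enantioconvergent nickel/pybox Negishi alpha-arylation that sets C3 as S in the same operation.
- Aryl half: the chromene pyran ring is built first, from 4-bromo-3-methoxyphenol by O-propargylation and a propargyl Claisen/electrocyclisation cascade; the bromide then becomes the zinc reagent.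
- Ketone half: the chromanone ring is bought intact (7-hydroxychroman-4-one), protected as the TIPS ether and brominated at C3 through its silyl enol ether.
- The two bicycles are joined last, and the phenol is then released with buffered fluoride under cold, base-free conditions.

Key step: step 7

Remark: the sense of induction of the pybox–nickel catalyst on this cyclic bromide cannot be predicted with confidence, so the ligand antipode is left open and is fixed by a pilot coupling with assignment of the product.

**Route**

Step 1
Reactants: 1 4-bromo-3-methoxyphenol; 2 3-chloro-3-methylbut-1-yne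
Product: 3 1-bromo-2-methoxy-4-[(2-methylbut-3-yn-2-yl)oxy]benzene
Conditions: CuCl2·2H2O (cat.), DBU, MeCN, 0 °C
Reagents that add atoms: none
Why: Copper-catalysed propargylic etherification, in which the copper acetylide of 2 ionises at the tertiary carbon and is trapped by the DBU-generated phenoxide, is a reliable way to aryl 1,1-dimethylpropargyl ethers and leaves the aryl bromide untouched.

Step 2
Reactants: 3 1-bromo-2-methoxy-4-[(2-methylbut-3-yn-2-yl)oxy]benzene
Product: 6 6-bromo-7-methoxy-2,2-dimethyl-2H-chromene, via allenylphenol 4 (not isolated), via ortho-quinone methide 5 (not isolated)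
Conditions: PhNEt2, 185 °C; chromatography
Reagents that add atoms: none
Why: Aromatic propargyl Claisen rearrangement to allenylphenol 4, 1,5-hydrogen shift to the Z-configured quinone methide 5 and oxa-6π electrocyclisation should close the pyran ring at the ortho carbon para to OMe, which is far less hindered than the carbon between the two oxygens; any isomer closed there would be removed by chromatography.

Step 3
Reactants: 7 7-hydroxychroman-4-one
Product: 8 7-(triisopropylsilyloxy)chroman-4-one
Conditions: TIPSCl, imidazole, DMF, rt
Reagents that add atoms: triisopropylsilyl chloride, CC(C)[Si](Cl)(C(C)C)C(C)C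
Why: Imidazole-promoted silylation of the phenol masks the acidic OH that would quench the arylzinc, and the bulky aryl TIPS ether should survive enol silane formation, NBS and the organozinc.

Step 4
Reactants: 8 7-(triisopropylsilyloxy)chroman-4-one
Product: 9 triisopropyl{[4-(trimethylsilyloxy)-2H-chromen-7-yl]oxy}silane
Conditions: TMSOTf, Et3N, CH2Cl2, 0 °C; pentane, cold NaHCO3 wash, used crude
Reagents that add atoms: trimethylsilyl trifluoromethanesulfonate, C[Si](C)(C)OS(=O)(=O)C(F)(F)F
Why: Soft enolisation with TMSOTf/Et3N gives the only possible silyl enol ether (C3=C4) without a free metal enolate that could expel the ring aryloxide.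

Step 5
Reactants: 9 triisopropyl{[4-(trimethylsilyloxy)-2H-chromen-7-yl]oxy}silane
Product: 10 rac-3-bromo-7-(triisopropylsilyloxy)chroman-4-one
Conditions: NBS, THF, −78 °C; cold aqueous work-up without base, rapid filtration through silica, stored cold
Reagents that add atoms: N-bromosuccinimide, O=C1CCC(=O)N1Br
Why: Electrophilic alpha-bromination of a silyl enol ether with NBS is specific for C3 and avoids Br2/HBr, so the electron-rich arene should not be brominated and base-free cold handling should prevent HBr loss to the chromone; the bromide is racemic, which the coupling accepts.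

Step 6
Reactants: 6 6-bromo-7-methoxy-2,2-dimethyl-2H-chromene
Product: 12 (7-methoxy-2,2-dimethyl-2H-chromen-6-yl)zinc iodide, via aryllithium 11 (not isolated)
Conditions: t-BuLi (2 equiv), THF, −78 °C; then ZnI2, THF, −78 °C to rt; diluted with glyme, titrated and used directly as a solution
Reagents that add atoms: zinc iodide, I[Zn]I
Why: Bromine–lithium exchange (the second equivalent of t-BuLi destroys t-BuBr) gives the ortho-methoxy-stabilised aryllithium 11, and transmetalation with ZnI2 gives the weakly basic arylzinc iodide the coupling needs; the chromene has no acidic or electrophilic site at −78 °C.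

Step 7
Reactants: 10 rac-3-bromo-7-(triisopropylsilyloxy)chroman-4-one; 12 (7-methoxy-2,2-dimethyl-2H-chromen-6-yl)zinc iodide
Product: 13 (3S)-3-(7-methoxy-2,2-dimethyl-2H-chromen-6-yl)-7-(triisopropylsilyloxy)chroman-4-one
Conditions: NiCl2·glyme (10 mol %), chiral pybox ligand (13 mol %; e.g. 2,6-bis[(4R)-4-phenyl-4,5-dihydrooxazol-2-yl]pyridine or its antipode, chosen in a pilot run), 12 (1.4 equiv), glyme/THF, −30 °C; quench at −30 °C with pH 7 buffer, quick chromatography on neutral silica
Reagents that add atoms: none
Why: Proposed new method: monovalent nickel bound to the chiral pybox should abstract bromine from either enantiomer of 10 to give a planar C3 radical conjugated with the C4 carbonyl, which is captured by the aryl–nickel complex formed by transmetalation from 12, and reductive elimination from trivalent nickel then forms the bond from C3 to chromene C6. The closest known reaction type is the nickel/pybox-catalysed stereoconvergent Negishi arylation of racemic acyclic alpha-bromo ketones with arylzinc iodides; the extension lies in the cyclic 3-bromochroman-4-one, with a ring oxygen beta to the halide, and in the ortho-methoxy arylzinc. No ring is closed, since two preformed bicycles are joined. The single stereocentre C3 is set under catalyst control, the chiral ligand deciding which face of the planar radical is arylated, so both enantiomers of the bromide should converge on 3S and no resolution is needed. The step needs chemoselectivity for the activated alpha-keto C–Br bond, which is the only electrophilic site (chromene alkene and silyl ether are inert), and it needs HBr loss and aryloxide expulsion to be suppressed, which the radical (non-enolate) pathway and the inability of the ring to reach a syn-coplanar Ni–C3–C2–O1 geometry should secure. The arylzinc is too weakly basic at −30 °C to enolise the tertiary alpha-aryl ketone, so the new centre should survive to the cold neutral work-up.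

Step 8
Reactants: 13 (3S)-3-(7-methoxy-2,2-dimethyl-2H-chromen-6-yl)-7-(triisopropylsilyloxy)chroman-4-one
Product: 14 (3S)-7-hydroxy-3-(7-methoxy-2,2-dimethyl-2H-chromen-6-yl)chroman-4-one
Conditions: Et3N·3HF, THF, 0 °C (pyridine-buffered HF·pyridine if slow); pH 7 buffer work-up; ee checked by chiral HPLC
Reagents that add atoms: none
Why: Fluoride-mediated Si–O cleavage in a slightly acidic, buffered medium avoids the phenoxide- or base-promoted enolisation that would epimerise C3, and the chromene alkene and ketone are inert to it.

**Compound list**

1 | 4-bromo-3-methoxyphenol | COc1cc(O)ccc1Br | starting material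
2 | 3-chloro-3-methylbut-1-yne | C#CC(C)(C)Cl | starting material
3 | 1-bromo-2-methoxy-4-[(2-methylbut-3-yn-2-yl)oxy]benzene | COc1cc(OC(C)(C)C#C)ccc1Br | intermediate
4 | 4-bromo-5-methoxy-2-(3-methylbuta-1,2-dien-1-yl)phenol | COc1cc(O)c(C=C=C(C)C)cc1Br | intermediate
5 | (6Z)-4-bromo-3-methoxy-6-(3-methylbut-2-en-1-ylidene)cyclohexa-2,4-dien-1-one | COC1=CC(=O)/C(=C\C=C(C)C)C=C1Br | intermediate
6 | 6-bromo-7-methoxy-2,2-dimethyl-2H-chromene | COc1cc2c(cc1Br)C=CC(C)(C)O2 | intermediate
7 | 7-hydroxychroman-4-one | O=C1CCOc2cc(O)ccc12 | starting material
8 | 7-(triisopropylsilyloxy)chroman-4-one | CC(C)[Si](C(C)C)(C(C)C)Oc1ccc2c(c1)OCCC2=O | intermediate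
9 | triisopropyl{[4-(trimethylsilyloxy)-2H-chromen-7-yl]oxy}silane | CC(C)[Si](C(C)C)(C(C)C)Oc1ccc2c(c1)OCC=C2O[Si](C)(C)C | intermediate
10 | rac-3-bromo-7-(triisopropylsilyloxy)chroman-4-one | CC(C)[Si](C(C)C)(C(C)C)Oc1ccc2c(c1)OCC(Br)C2=O | intermediate
11 | (7-methoxy-2,2-dimethyl-2H-chromen-6-yl)lithium | COc1cc2c(cc1[Li])C=CC(C)(C)O2 | intermediate
12 | (7-methoxy-2,2-dimethyl-2H-chromen-6-yl)zinc iodide | COc1cc2c(cc1[Zn]I)C=CC(C)(C)O2 | intermediate
13 | (3S)-3-(7-methoxy-2,2-dimethyl-2H-chromen-6-yl)-7-(triisopropylsilyloxy)chroman-4-one | COc1cc2c(cc1[C@H]1COc3cc(O[Si](C(C)C)(C(C)C)C(C)C)ccc3C1=O)C=CC(C)(C)O2 | intermediate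
14 | (3S)-7-hydroxy-3-(7-methoxy-2,2-dimethyl-2H-chromen-6-yl)chroman-4-one | COc1cc2c(cc1[C@H]1COc3cc(O)ccc3C1=O)C=CC(C)(C)O2 | target

**Step count**

Total steps: 8. Longest linear sequence: 5 steps (1 → 3 → 6 → 12 → 13 → 14, or equally 7 → 8 → 9 → 10 → 13 → 14).

**Steps most likely to fail**

Step 7 (proposed new method). Transmetalation of the hindered ortho-methoxy arylzinc may be slow, so that the bromide is consumed by reduction or by HBr loss to the chromone, or the catalyst may discriminate poorly between the faces of the cyclic radical. The fallback uses known chemistry and sets out from 8 and 6. Palladium-catalysed ketone alpha-arylation (Pd2(dba)3, XPhos, NaOtBu or K3PO4, toluene, 70 °C) should give racemic 3-(7-methoxy-2,2-dimethyl-2H-chromen-6-yl)-7-(triisopropylsilyloxy)chroman-4-one F1. Asymmetric transfer hydrogenation with dynamic kinetic resolution (RuCl[(S,S)-TsDPEN](p-cymene), HCO2H/Et3N, EtOAc, 40 °C) then follows, in which C3 epimerises under the amine while the catalyst reduces one enantiomer. It should give cis-(3S,4S)-3-(7-methoxy-2,2-dimethyl-2H-chromen-6-yl)-7-(triisopropylsilyloxy)chroman-4-ol F2. The (S,S) catalyst is expected to give the 4S carbinol by analogy with aryl alkyl ketones, to be confirmed. Dess–Martin periodinane (CH2Cl2, 0 °C, no amine) re-forms the C4 ketone without touching C3 and comes back to the route at 13.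

Step 2. The Claisen cascade may close partly at the ortho carbon between the two oxygens, or the material may decompose at the temperature required. The fallback sets out from 1 and replaces the pericyclic cascade by a polar annulation. Friedel–Crafts acylation/oxa-Michael ring closure with 3-methylbut-2-enoic acid in P2O5/MeSO3H (70 °C) is directed para to OMe and should give 6-bromo-7-methoxy-2,2-dimethylchroman-4-one F3. NaBH4 (MeOH, 0 °C) gives 6-bromo-7-methoxy-2,2-dimethylchroman-4-ol F4, and brief acid-catalysed dehydration (cat. TsOH, toluene, heat) comes back to the route at 6.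

Step 8. Enolisation at C3 during silyl cleavage, with fluoride or the liberated phenoxide acting as base, may erode the ee. The fallback sets out from 13 and replaces stereoretentive deprotection by resolution with recycling. The silyl ether is cleaved without stereochemical constraint (TBAF, THF) to racemic 7-hydroxy-3-(7-methoxy-2,2-dimethyl-2H-chromen-6-yl)chroman-4-one F5 (or scalemic material). The enantiomers are separated by preparative chromatography on a chiral stationary phase, and the unwanted 3R enantiomer is re-equilibrated with catalytic base and recycled. This comes back to the route at 14.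

**Further compounds**

F1 | step 7 | rac-3-(7-methoxy-2,2-dimethyl-2H-chromen-6-yl)-7-(triisopropylsilyloxy)chroman-4-one | COc1cc2c(cc1C1COc3cc(O[Si](C(C)C)(C(C)C)C(C)C)ccc3C1=O)C=CC(C)(C)O2
F2 | step 7 | (3S,4S)-3-(7-methoxy-2,2-dimethyl-2H-chromen-6-yl)-7-(triisopropylsilyloxy)chroman-4-ol | COc1cc2c(cc1[C@H]1COc3cc(O[Si](C(C)C)(C(C)C)C(C)C)ccc3[C@H]1O)C=CC(C)(C)O2
F3 | step 2 | 6-bromo-7-methoxy-2,2-dimethylchroman-4-one | COc1cc2c(cc1Br)C(=O)CC(C)(C)O2
F4 | step 2 | rac-6-bromo-7-methoxy-2,2-dimethylchroman-4-ol | COc1cc2c(cc1Br)C(O)CC(C)(C)O2
F5 | step 8 | rac-7-hydroxy-3-(7-methoxy-2,2-dimethyl-2H-chromen-6-yl)chroman-4-one | COc1cc2c(cc1C1COc3cc(O)ccc3C1=O)C=CC(C)(C)O2
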